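**Retrosynthetic overview**
1. Quinone ⇐ 2,6-dialkyl-1,4-dimethoxybenzene by oxidative demethylation (last step).
2. Butenolide ⇐ α-phenylsulfanyl γ-lactone (sulfoxide elimination) ⇐ (S)-terminal epoxide + (phenylsulfanyl)acetic acid dianion, then α-alkylation with 5-bromo-2-methylpent-2-ene.
3. C5'–C6' bond ⇐ Negishi coupling of a homoallylic zinc (fragment A, arene half) with an (E)-vinyl iodide (fragment B, chiral half); both E-alkenes come from Zr-catalysed methylalumination of terminal alkynes.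
4. Stereocentre ⇐ ketoreductase reduction of ethyl 4-chloroacetoacetate; the ester end becomes the alkyne, the CH2Cl end becomes the epoxide.
5. Ring order: benzene ring bought → oxirane (step 15) → γ-lactone (step 16) → butenolide (step 19) → quinone (step 20).

Assumption: compounds 1, 6, 11, 22 and 26 are taken as commercially available; chain atoms are counted C1' (benzylic CH2) to C8' (CH2 next to the lactone).

**Route**

Step 1
Reactants: 1 4-methoxy-2-methylphenol
Product: 2 2-hydroxy-5-methoxy-3-methylbenzaldehyde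
Conditions: MgCl2, Et3N, (CH2O)n, MeCN, reflux
Reagents that add atoms: paraformaldehyde (as formaldehyde), C=O
Why: Casnati–Skattebøl ortho-formylation, in which the magnesium phenoxide delivers formaldehyde only to the free position ortho to OH and a second formaldehyde oxidises the benzylic alkoxide to the aldehyde.

Step 2
Reactants: 2 2-hydroxy-5-methoxy-3-methylbenzaldehyde
Product: 3 2,5-dimethoxy-3-methylbenzaldehyde
Conditions: MeI, K2CO3, DMF, rt
Reagents that add atoms: iodomethane, CI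
Why: Williamson O-methylation of the phenoxide (SN2 on MeI), to which the aldehyde is inert.

Step 3
Reactants: 3 2,5-dimethoxy-3-methylbenzaldehyde
Product: 4 (2,5-dimethoxy-3-methylphenyl)methanol
Conditions: NaBH4, MeOH, 0 °C
Reagents that add atoms: none
Why: Hydride reduction of the aryl aldehyde to the benzylic alcohol, with nothing else reducible in the molecule.

Step 4
Reactants: 4 (2,5-dimethoxy-3-methylphenyl)methanol
Product: 5 1-(chloromethyl)-2,5-dimethoxy-3-methylbenzene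
Conditions: SOCl2, CH2Cl2, 0 °C→rt
Reagents that add atoms: thionyl chloride, ClS(Cl)=O
Why: Chlorodehydroxylation through the chlorosulfite, fast for an electron-rich benzylic alcohol and harmless to the aryl ethers.

Step 5
Reactants: 5 1-(chloromethyl)-2,5-dimethoxy-3-methylbenzene; 6 tert-butyl(but-3-yn-1-yloxy)dimethylsilane
Product: 8 tert-butyl{[(E)-5-(2,5-dimethoxy-3-methylphenyl)-3-methylpent-3-enyl]oxy}dimethylsilane, via alkenylalane 7 (not isolated)
Conditions: 6, Me3Al (2 equiv), Cp2ZrCl2 (0.25 equiv), ClCH2CH2Cl, rt; then 5, Pd(PPh3)4 (5 mol %), THF, rt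
Reagents that add atoms: trimethylaluminium, C[Al](C)C
Why: Negishi zirconium-catalysed methylalumination adds Me and Al syn across the terminal alkyne (Me to the internal carbon), and the palladium-catalysed alkenyl–benzyl cross-coupling replaces Al with retention, which fixes the E trisubstituted alkene.

Step 6
Reactants: 8 tert-butyl{[(E)-5-(2,5-dimethoxy-3-methylphenyl)-3-methylpent-3-enyl]oxy}dimethylsilane
Product: 9 (E)-5-(2,5-dimethoxy-3-methylphenyl)-3-methylpent-3-en-1-ol
Conditions: Bu4NF, THF, rt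
Reagents that add atoms: none
Why: Fluoride-induced desilylation frees the primary alcohol and leaves the alkene and aryl ethers untouched.

Step 7
Reactants: 9 (E)-5-(2,5-dimethoxy-3-methylphenyl)-3-methylpent-3-en-1-ol
Product: 10 1-[(E)-5-iodo-3-methylpent-2-enyl]-2,5-dimethoxy-3-methylbenzene
Conditions: I2, PPh3, imidazole, CH2Cl2, 0 °C→rt
Reagents that add atoms: iodine, II
Why: Appel-type iodination (Garegg–Samuelsson), in which iodide displaces the alkoxyphosphonium group by SN2 at the primary carbon.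

Step 8
Reactants: 11 ethyl 4-chloro-3-oxobutanoate
Product: 12 ethyl (S)-4-chloro-3-hydroxybutanoate
Conditions: ketoreductase (NADPH-dependent, S-selective for this ketone), NADP+ (cat.), iPrOH (10% v/v), phosphate buffer pH 7.0, 30 °C
Reagents that add atoms: none
Why: Ketoreductase-catalysed asymmetric reduction of the β-keto ester (NADPH recycled from iPrOH by the same enzyme) delivers hydride to one face of the ketone and sets the only stereocentre as S in >99% ee.

Step 9
Reactants: 12 ethyl (S)-4-chloro-3-hydroxybutanoate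
Product: 13 ethyl (S)-3-[(tert-butyldimethylsilyl)oxy]-4-chlorobutanoate
Conditions: TBSCl, imidazole, DMF, rt
Reagents that add atoms: tert-butyldimethylsilyl chloride, CC(C)(C)[Si](C)(C)Cl
Why: Imidazole-promoted silylation of the secondary alcohol blocks retro-aldol and elimination pathways in the following steps.

Step 10
Reactants: 13 ethyl (S)-3-[(tert-butyldimethylsilyl)oxy]-4-chlorobutanoate
Product: 14 (S)-3-[(tert-butyldimethylsilyl)oxy]-4-chlorobutanal
Conditions: iBu2AlH (1.1 equiv), CH2Cl2, −78 °C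
Reagents that add atoms: none
Why: Partial ester reduction works because the tetrahedral aluminium hemiacetal is stable at −78 °C and releases the aldehyde only on work-up, and the stereocentre is β to the carbonyl so it cannot epimerise.

Step 11
Reactants: 14 (S)-3-[(tert-butyldimethylsilyl)oxy]-4-chlorobutanal
Product: 15 (S)-tert-butyl[(1-chloropent-4-yn-2-yl)oxy]dimethylsilane
Conditions: dimethyl (1-diazo-2-oxopropyl)phosphonate, K2CO3, MeOH, 0 °C→rt
Reagents that add atoms: dimethyl (1-diazo-2-oxopropyl)phosphonate, CC(=O)C(=[N+]=[N-])P(=O)(OC)OC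
Why: Ohira–Bestmann (Seyferth–Gilbert) homologation, in which the diazomethylphosphonate anion adds to the aldehyde and the derived alkylidene carbene rearranges to the terminal alkyne under conditions mild enough for a β-silyloxy aldehyde.

Step 12
Reactants: 15 (S)-tert-butyl[(1-chloropent-4-yn-2-yl)oxy]dimethylsilane
Product: 17 tert-butyl{[(2S,4E)-1-chloro-5-iodo-4-methylpent-4-en-2-yl]oxy}dimethylsilane, via alkenylalane 16 (not isolated)
Conditions: Me3Al (2.5 equiv), Cp2ZrCl2 (0.25 equiv), ClCH2CH2Cl, rt; then I2, THF, −30→0 °C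
Reagents that add atoms: trimethylaluminium, C[Al](C)C; iodine, II
Why: Negishi zirconium-catalysed methylalumination (syn, Me to the internal carbon) followed by iodinolysis of the C–Al bond with retention gives the E vinyl iodide, and the remote stereocentre is not involved.

Step 13
Reactants: 10 1-[(E)-5-iodo-3-methylpent-2-enyl]-2,5-dimethoxy-3-methylbenzene; 17 tert-butyl{[(2S,4E)-1-chloro-5-iodo-4-methylpent-4-en-2-yl]oxy}dimethylsilane
Product: 19 tert-butyl{[(2S,4E,8E)-1-chloro-10-(2,5-dimethoxy-3-methylphenyl)-4,8-dimethyldeca-4,8-dien-2-yl]oxy}dimethylsilane, via alkylzinc iodide 18 (not isolated)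
Conditions: 10, Zn (dust), LiCl, THF, 40 °C; then 17, Pd(dppf)Cl2 (5 mol %), THF, rt→45 °C
Reagents that add atoms: none
Why: Negishi cross-coupling, in which zinc insertion into the primary iodide and palladium-catalysed sp3–sp2 coupling with the vinyl iodide retain alkene geometry and tolerate the alkyl chloride and silyl ether.

Step 14
Reactants: 19 tert-butyl{[(2S,4E,8E)-1-chloro-10-(2,5-dimethoxy-3-methylphenyl)-4,8-dimethyldeca-4,8-dien-2-yl]oxy}dimethylsilane
Product: 20 (2S,4E,8E)-1-chloro-10-(2,5-dimethoxy-3-methylphenyl)-4,8-dimethyldeca-4,8-dien-2-ol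
Conditions: HF·pyridine, THF, 0 °C→rt
Reagents that add atoms: none
Why: Acidic fluoride desilylation frees the secondary alcohol without base, so the chlorohydrin is isolated cleanly.

Step 15
Reactants: 20 (2S,4E,8E)-1-chloro-10-(2,5-dimethoxy-3-methylphenyl)-4,8-dimethyldeca-4,8-dien-2-ol
Product: 21 (S)-2-[(2E,6E)-8-(2,5-dimethoxy-3-methylphenyl)-2,6-dimethylocta-2,6-dienyl]oxirane
Conditions: K2CO3, MeOH, rt
Reagents that add atoms: none
Why: Intramolecular Williamson etherification (SN2 at the CH2Cl carbon) closes the oxirane without breaking the C–O bond at the stereocentre, so configuration is retained.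

Step 16
Reactants: 21 (S)-2-[(2E,6E)-8-(2,5-dimethoxy-3-methylphenyl)-2,6-dimethylocta-2,6-dienyl]oxirane; 22 (phenylsulfanyl)acetic acid
Product: 25 (5S)-5-[(2E,6E)-8-(2,5-dimethoxy-3-methylphenyl)-2,6-dimethylocta-2,6-dienyl]-3-(phenylsulfanyl)oxolan-2-one (both C3 epimers), via dilithium dianion 23 (not isolated), via hydroxy acid 24 (not isolated)
Conditions: 22, LiN(iPr)2 (2.1 equiv), THF, −78→0 °C; 21, 0 °C→rt; aq. HCl; then TsOH (cat.), CH2Cl2, rt
Reagents that add atoms: none
Why: The carboxylic acid dianion opens the terminal epoxide by SN2 attack at the unsubstituted carbon, and acid-catalysed lactonisation of the γ-hydroxy acid closes the ring with the stereocentre untouched.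

Step 17
Reactants: 25 (5S)-5-[(2E,6E)-8-(2,5-dimethoxy-3-methylphenyl)-2,6-dimethylocta-2,6-dienyl]-3-(phenylsulfanyl)oxolan-2-one; 26 5-bromo-2-methylpent-2-ene
Product: 28 (5S)-5-[(2E,6E)-8-(2,5-dimethoxy-3-methylphenyl)-2,6-dimethylocta-2,6-dienyl]-3-(4-methylpent-3-enyl)-3-(phenylsulfanyl)oxolan-2-one (both C3 epimers), via lithium enolate 27 (not isolated)
Conditions: LiN(iPr)2 (1.1 equiv), THF/DMPU, −78 °C; then 26, NaI (cat.), −78→0 °C
Reagents that add atoms: none
Why: SN2 alkylation of the sulfur-stabilised lactone enolate installs the 4-methylpent-3-enyl chain, and the new C3 centre is destroyed in step 19 so its configuration does not matter.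

Step 18
Reactants: 28 (5S)-5-[(2E,6E)-8-(2,5-dimethoxy-3-methylphenyl)-2,6-dimethylocta-2,6-dienyl]-3-(4-methylpent-3-enyl)-3-(phenylsulfanyl)oxolan-2-one
Product: 29 (5S)-5-[(2E,6E)-8-(2,5-dimethoxy-3-methylphenyl)-2,6-dimethylocta-2,6-dienyl]-3-(4-methylpent-3-enyl)-3-(phenylsulfinyl)oxolan-2-one (diastereomer mixture)
Conditions: mCPBA (1.0 equiv), CH2Cl2, −78 °C
Reagents that add atoms: 3-chloroperoxybenzoic acid, O=C(OO)c1cccc(Cl)c1
Why: Peracid oxidation of a sulfide to the sulfoxide is far faster than epoxidation of trisubstituted alkenes at −78 °C, so one equivalent is chemoselective.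

Step 19
Reactants: 29 (5S)-5-[(2E,6E)-8-(2,5-dimethoxy-3-methylphenyl)-2,6-dimethylocta-2,6-dienyl]-3-(4-methylpent-3-enyl)-3-(phenylsulfinyl)oxolan-2-one
Product: 30 (S)-5-[(2E,6E)-8-(2,5-dimethoxy-3-methylphenyl)-2,6-dimethylocta-2,6-dienyl]-3-(4-methylpent-3-enyl)furan-2(5H)-one
Conditions: toluene, 110 °C
Reagents that add atoms: none
Why: Thermal sulfoxide syn-elimination towards the ring CH2 gives the conjugated endocyclic butenolide under neutral conditions, so the now acidic C5 stereocentre is not epimerised.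

Step 20
Reactants: 30 (S)-5-[(2E,6E)-8-(2,5-dimethoxy-3-methylphenyl)-2,6-dimethylocta-2,6-dienyl]-3-(4-methylpent-3-enyl)furan-2(5H)-one
Product: 31 2-methyl-6-{(2E,6E)-3,7-dimethyl-8-[(2S)-4-(4-methylpent-3-enyl)-5-oxo-2,5-dihydrofuran-2-yl]octa-2,6-dienyl}cyclohexa-2,5-diene-1,4-dione
Conditions: (NH4)2Ce(NO3)6 (2.5 equiv), MeCN/H2O (2:1), 0 °C
Reagents that add atoms: water, O
Why: Oxidative demethylation of the 1,4-dimethoxyarene by tetravalent cerium (two one-electron oxidations with water attack at the ipso carbons) gives the para-quinone, while the isolated alkenes and the butenolide survive the short, cold reaction.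

**Compound list**
1 | 4-methoxy-2-methylphenol | COc1ccc(O)c(C)c1 | starting material
2 | 2-hydroxy-5-methoxy-3-methylbenzaldehyde | COc1cc(C)c(O)c(C=O)c1 | intermediate
3 | 2,5-dimethoxy-3-methylbenzaldehyde | COc1cc(C)c(OC)c(C=O)c1 | intermediate
4 | (2,5-dimethoxy-3-methylphenyl)methanol | COc1cc(C)c(OC)c(CO)c1 | intermediate
5 | 1-(chloromethyl)-2,5-dimethoxy-3-methylbenzene | COc1cc(C)c(OC)c(CCl)c1 | intermediate
6 | tert-butyl(but-3-yn-1-yloxy)dimethylsilane | C#CCCO[Si](C)(C)C(C)(C)C | starting material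
7 | {(E)-4-[(tert-butyldimethylsilyl)oxy]-2-methylbut-1-enyl}dimethylalumane | C[Al](C)/C=C(\C)CCO[Si](C)(C)C(C)(C)C | intermediate
8 | tert-butyl{[(E)-5-(2,5-dimethoxy-3-methylphenyl)-3-methylpent-3-enyl]oxy}dimethylsilane | CC(C)(C)[Si](C)(C)OCC/C(C)=C/Cc1cc(OC)cc(C)c1OC | intermediate
9 | (E)-5-(2,5-dimethoxy-3-methylphenyl)-3-methylpent-3-en-1-ol | OCC/C(C)=C/Cc1cc(OC)cc(C)c1OC | intermediate
10 | 1-[(E)-5-iodo-3-methylpent-2-enyl]-2,5-dimethoxy-3-methylbenzene | ICC/C(C)=C/Cc1cc(OC)cc(C)c1OC | intermediate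
11 | ethyl 4-chloro-3-oxobutanoate | CCOC(=O)CC(=O)CCl | starting material
12 | ethyl (S)-4-chloro-3-hydroxybutanoate | ClC[C@H](CC(=O)OCC)O | intermediate
13 | ethyl (S)-3-[(tert-butyldimethylsilyl)oxy]-4-chlorobutanoate | ClC[C@H](CC(=O)OCC)O[Si](C)(C)C(C)(C)C | intermediate
14 | (S)-3-[(tert-butyldimethylsilyl)oxy]-4-chlorobutanal | ClC[C@H](CC=O)O[Si](C)(C)C(C)(C)C | intermediate
15 | (S)-tert-butyl[(1-chloropent-4-yn-2-yl)oxy]dimethylsilane | ClC[C@H](CC#C)O[Si](C)(C)C(C)(C)C | intermediate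
16 | {(1E,4S)-4-[(tert-butyldimethylsilyl)oxy]-5-chloro-2-methylpent-1-enyl}dimethylalumane | ClC[C@H](C/C(C)=C/[Al](C)C)O[Si](C)(C)C(C)(C)C | intermediate
17 | tert-butyl{[(2S,4E)-1-chloro-5-iodo-4-methylpent-4-en-2-yl]oxy}dimethylsilane | ClC[C@H](C/C(C)=C/I)O[Si](C)(C)C(C)(C)C | intermediate
18 | [(E)-5-(2,5-dimethoxy-3-methylphenyl)-3-methylpent-3-enyl]zinc iodide | I[Zn]CC/C(C)=C/Cc1cc(OC)cc(C)c1OC | intermediate
19 | tert-butyl{[(2S,4E,8E)-1-chloro-10-(2,5-dimethoxy-3-methylphenyl)-4,8-dimethyldeca-4,8-dien-2-yl]oxy}dimethylsilane | ClC[C@H](C/C(C)=C/CC/C(C)=C/Cc1cc(OC)cc(C)c1OC)O[Si](C)(C)C(C)(C)C | intermediate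
20 | (2S,4E,8E)-1-chloro-10-(2,5-dimethoxy-3-methylphenyl)-4,8-dimethyldeca-4,8-dien-2-ol | ClC[C@H](C/C(C)=C/CC/C(C)=C/Cc1cc(OC)cc(C)c1OC)O | intermediate
21 | (S)-2-[(2E,6E)-8-(2,5-dimethoxy-3-methylphenyl)-2,6-dimethylocta-2,6-dienyl]oxirane | C1[C@H](C/C(C)=C/CC/C(C)=C/Cc2cc(OC)cc(C)c2OC)O1 | intermediate
22 | (phenylsulfanyl)acetic acid | OC(=O)CSc1ccccc1 | starting material
23 | dilithium 2-(phenylsulfanyl)ethene-1,1-diolate (dianion of 22) | [Li+].[Li+].[O-]C([O-])=CSc1ccccc1 | intermediate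
24 | (4S,6E,10E)-12-(2,5-dimethoxy-3-methylphenyl)-4-hydroxy-6,10-dimethyl-2-(phenylsulfanyl)dodeca-6,10-dienoic acid (both C2 epimers) | OC(=O)C(Sc1ccccc1)C[C@H](C/C(C)=C/CC/C(C)=C/Cc1cc(OC)cc(C)c1OC)O | intermediate
25 | (5S)-5-[(2E,6E)-8-(2,5-dimethoxy-3-methylphenyl)-2,6-dimethylocta-2,6-dienyl]-3-(phenylsulfanyl)oxolan-2-one (both C3 epimers) | C1(Sc2ccccc2)C[C@H](C/C(C)=C/CC/C(C)=C/Cc2cc(OC)cc(C)c2OC)OC1=O | intermediate
26 | 5-bromo-2-methylpent-2-ene | CC(C)=CCCBr | starting material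
27 | lithium enolate of 25 | [Li+].[O-]C1=C(Sc2ccccc2)C[C@H](C/C(C)=C/CC/C(C)=C/Cc2cc(OC)cc(C)c2OC)O1 | intermediate
28 | (5S)-5-[(2E,6E)-8-(2,5-dimethoxy-3-methylphenyl)-2,6-dimethylocta-2,6-dienyl]-3-(4-methylpent-3-enyl)-3-(phenylsulfanyl)oxolan-2-one (both C3 epimers) | CC(C)=CCCC1(Sc2ccccc2)C[C@H](C/C(C)=C/CC/C(C)=C/Cc2cc(OC)cc(C)c2OC)OC1=O | intermediate
29 | (5S)-5-[(2E,6E)-8-(2,5-dimethoxy-3-methylphenyl)-2,6-dimethylocta-2,6-dienyl]-3-(4-methylpent-3-enyl)-3-(phenylsulfinyl)oxolan-2-one (diastereomer mixture) | CC(C)=CCCC1(S(=O)c2ccccc2)C[C@H](C/C(C)=C/CC/C(C)=C/Cc2cc(OC)cc(C)c2OC)OC1=O | intermediate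
30 | (S)-5-[(2E,6E)-8-(2,5-dimethoxy-3-methylphenyl)-2,6-dimethylocta-2,6-dienyl]-3-(4-methylpent-3-enyl)furan-2(5H)-one | CC(C)=CCCC1=C[C@H](C/C(C)=C/CC/C(C)=C/Cc2cc(OC)cc(C)c2OC)OC1=O | intermediate
31 | 2-methyl-6-{(2E,6E)-3,7-dimethyl-8-[(2S)-4-(4-methylpent-3-enyl)-5-oxo-2,5-dihydrofuran-2-yl]octa-2,6-dienyl}cyclohexa-2,5-diene-1,4-dione | CC(C)=CCCC1=C[C@H](C/C(C)=C/CC/C(C)=C/CC2=CC(=O)C=C(C)C2=O)OC1=O | target

**Step count**
Total: 20 steps. Longest linear sequence: 15 steps (1 → 31 through steps 1–7 and 13–20); the chiral branch 11 → 17 is 5 steps (8–12).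

**Three steps most likely to fail, each with a fallback**

Step 13 (alkyl–alkenyl Negishi coupling). Zinc insertion may be sluggish, and β-hydride loss from the alkylpalladium can lower the yield. The fallback replaces the zinc route with a B-alkyl Suzuki–Miyaura coupling and sets out from iodide 10. Treatment with tBuLi (2 equiv, Et2O, −78 °C) and then 9-methoxy-9-borabicyclo[3.3.1]nonane gives lithium [(E)-5-(2,5-dimethoxy-3-methylphenyl)-3-methylpent-3-enyl](methoxy)-9-borabicyclo[3.3.1]nonan-9-uide F1. This borate is coupled with 17 (Pd(dppf)Cl2, AsPh3, aq. K3PO4, DMF, rt), and the fallback comes back to the route at 19.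

Step 17 (alkylation of the hindered lactone enolate). The homoallylic bromide can undergo E2 elimination to a diene, and the enolate may react slowly. The fallback attaches the side chain to the acid before the epoxide is opened and sets out from 22 together with 26 and 21. The dianion of 22 (LiN(iPr)2, 2 equiv, THF) is alkylated with 26 to give 6-methyl-2-(phenylsulfanyl)hept-5-enoic acid F2. The dianion of F2 (LiN(iPr)2, 2 equiv) opens epoxide 21 at its CH2 terminus to give (4S,6E,10E)-12-(2,5-dimethoxy-3-methylphenyl)-4-hydroxy-6,10-dimethyl-2-(4-methylpent-3-enyl)-2-(phenylsulfanyl)dodeca-6,10-dienoic acid F3. Lactonisation of F3 (TsOH cat., CH2Cl2) comes back to the route at 28.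

Step 18 (sulfide oxidation in a triene, with the elimination of step 19). The peracid may epoxidise a trisubstituted alkene, and the sulfoxide may eliminate partly towards the side chain. The fallback builds the butenolide by Still–Gennari olefination and lactonisation, without peracid or sulfur, and sets out from epoxide 21 (replacing steps 16–19).
- Aq. KOH in DMSO at 90 °C opens 21 at the CH2 terminus to (2S,4E,8E)-10-(2,5-dimethoxy-3-methylphenyl)-4,8-dimethyldeca-4,8-diene-1,2-diol F4.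
- Et3SiCl and imidazole give (2S,4E,8E)-10-(2,5-dimethoxy-3-methylphenyl)-4,8-dimethyl-1,2-bis[(triethylsilyl)oxy]deca-4,8-diene F5.
- Swern oxidation ((COCl)2, DMSO, then Et3N, −78→−20 °C) converts the primary silyl ether directly into (2S,4E,8E)-10-(2,5-dimethoxy-3-methylphenyl)-4,8-dimethyl-2-[(triethylsilyl)oxy]deca-4,8-dienal F6.
- Separately, methyl bis(2,2,2-trifluoroethoxy)phosphorylacetate is alkylated with 26 (NaH, DMSO) to methyl 2-[bis(2,2,2-trifluoroethoxy)phosphoryl]-6-methylhept-5-enoate F7.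
- F7 with KN(SiMe3)2 and 18-crown-6 (THF, −78 °C) reacts with F6 to give methyl (2Z,4S,6E,10E)-12-(2,5-dimethoxy-3-methylphenyl)-6,10-dimethyl-2-(4-methylpent-3-enyl)-4-[(triethylsilyl)oxy]dodeca-2,6,10-trienoate F8.
- HF·pyridine removes the silyl group, the (Z)-hydroxy ester lactonises, and the fallback comes back to the route at 30.

Further compounds
F1 | step 13 | lithium [(E)-5-(2,5-dimethoxy-3-methylphenyl)-3-methylpent-3-enyl](methoxy)-9-borabicyclo[3.3.1]nonan-9-uide | [Li+].CO[B-]1(CC/C(C)=C/Cc2cc(OC)cc(C)c2OC)C2CCCC1CCC2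
F2 | step 17 | 6-methyl-2-(phenylsulfanyl)hept-5-enoic acid | OC(=O)C(CCC=C(C)C)Sc1ccccc1
F3 | step 17 | (4S,6E,10E)-12-(2,5-dimethoxy-3-methylphenyl)-4-hydroxy-6,10-dimethyl-2-(4-methylpent-3-enyl)-2-(phenylsulfanyl)dodeca-6,10-dienoic acid | OC(=O)C(CCC=C(C)C)(Sc1ccccc1)C[C@H](C/C(C)=C/CC/C(C)=C/Cc1cc(OC)cc(C)c1OC)O
F4 | step 18 | (2S,4E,8E)-10-(2,5-dimethoxy-3-methylphenyl)-4,8-dimethyldeca-4,8-diene-1,2-diol | OC[C@H](C/C(C)=C/CC/C(C)=C/Cc1cc(OC)cc(C)c1OC)O
F5 | step 18 | (2S,4E,8E)-10-(2,5-dimethoxy-3-methylphenyl)-4,8-dimethyl-1,2-bis[(triethylsilyl)oxy]deca-4,8-diene | CC[Si](CC)(CC)OC[C@H](C/C(C)=C/CC/C(C)=C/Cc1cc(OC)cc(C)c1OC)O[Si](CC)(CC)CC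
F6 | step 18 | (2S,4E,8E)-10-(2,5-dimethoxy-3-methylphenyl)-4,8-dimethyl-2-[(triethylsilyl)oxy]deca-4,8-dienal | O=C[C@H](C/C(C)=C/CC/C(C)=C/Cc1cc(OC)cc(C)c1OC)O[Si](CC)(CC)CC
F7 | step 18 | methyl 2-[bis(2,2,2-trifluoroethoxy)phosphoryl]-6-methylhept-5-enoate | COC(=O)C(CCC=C(C)C)P(=O)(OCC(F)(F)F)OCC(F)(F)F
F8 | step 18 | methyl (2Z,4S,6E,10E)-12-(2,5-dimethoxy-3-methylphenyl)-6,10-dimethyl-2-(4-methylpent-3-enyl)-4-[(triethylsilyl)oxy]dodeca-2,6,10-trienoate | COC(=O)/C(CCC=C(C)C)=C\[C@H](C/C(C)=C/CC/C(C)=C/Cc1cc(OC)cc(C)c1OC)O[Si](CC)(CC)CC
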